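**Retrosynthetic overview**

- Entonaemin A comes from its tris-TBS ether by one global desilylation; the orsellinate is carried from the start.
- Both rings come from one acyclic vinyl ketone/ynone: an amine-catalysed Rauhut–Currier closure forms the carbocycle (C8a–C4a) first, then an oxa-6π electrocyclisation closes the pyran (O2–C1) in the same flask.
- The acyclic α-hydroxy vinyl ketone comes from the C7–C8 bond: lithiated methoxyallene (an acryloyl anion equivalent) adds to an α-aroyloxy methyl ketone and sets C7, and the acetylide formed in the same pot adds to (E)-4-silyloxybut-2-enal to bring in the side chain.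
- The ketone comes from ozonolysis of an isopropenyl ester, made by Mitsunobu inversion of (S)-2-methylhex-1-en-5-yn-3-ol with bis-silylated orsellinic acid; the alcohol comes from asymmetric propargylation of methacrolein, which sets C6.

Assumption: the allenylboronate, silyloxyacetaldehyde, formyl ylide and methoxyallene are bought, and (S)-TRIP is taken to give the S alcohol in step 1 (if the sense is opposite, its antipode is used).

**Route**

Step 1
Reactants: 1 methacrolein; 2 allenylboronic acid pinacol ester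
Product: 3 (S)-2-methylhex-1-en-5-yn-3-ol
Conditions: (S)-TRIP (5 mol %), 4 Å MS, toluene, −20 °C; aqueous work-up
Reagents that add atoms: none
Why: Chiral-phosphoric-acid-catalysed asymmetric propargylation (SE2′ allenylboration through a closed six-membered transition state) delivers the propargyl group to one aldehyde face and sets the carbinol centre (future C6, here S, inverted in step 3).

Step 2
Reactants: 4 orsellinic acid
Product: 6 2,4-bis[(tert-butyldimethylsilyl)oxy]-6-methylbenzoic acid, via tris-silyl ester 5 (not isolated)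
Conditions: TBSCl (3.3 equiv), imidazole (6 equiv), DMF, rt; then AcOH/THF/H2O (3:1:1), rt
Reagents that add atoms: tert-butyldimethylsilyl chloride (TBSCl), CC(C)(C)[Si](C)(C)Cl
Why: Exhaustive silylation followed by selective hydrolysis of the labile silyl ester leaves the two aryl silyl ethers, which mask the phenols against the organolithium, ozone and amine steps.

Step 3
Reactants: 3 (S)-2-methylhex-1-en-5-yn-3-ol; 6 2,4-bis[(tert-butyldimethylsilyl)oxy]-6-methylbenzoic acid
Product: 7 (R)-2-methylhex-1-en-5-yn-3-yl 2,4-bis[(tert-butyldimethylsilyl)oxy]-6-methylbenzoate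
Conditions: PPh3, DIAD, toluene, 0 °C → rt
Reagents that add atoms: none
Why: Mitsunobu esterification, in which the carboxylate of the hindered acid attacks the activated carbinol carbon (not the shielded acyl carbon) by SN2 with inversion, S → R, giving the target configuration at C6.

Step 4
Reactants: 7 (R)-2-methylhex-1-en-5-yn-3-yl 2,4-bis[(tert-butyldimethylsilyl)oxy]-6-methylbenzoate
Product: 8 (R)-2-oxohex-5-yn-3-yl 2,4-bis[(tert-butyldimethylsilyl)oxy]-6-methylbenzoate
Conditions: O3, CH2Cl2/MeOH (4:1), Sudan Red 7B, −78 °C; then Me2S, −78 °C → rt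
Reagents that add atoms: ozone, [O-][O+]=O
Why: Ozonolysis with reductive work-up cleaves the electron-rich 1,1-disubstituted alkene much faster than the terminal alkyne or the silylated arene, giving the methyl ketone without touching the stereocentre.

Step 5
Reactants: 9 (tert-butyldimethylsilyloxy)acetaldehyde; 10 (triphenylphosphoranylidene)acetaldehyde
Product: 11 (E)-4-[(tert-butyldimethylsilyl)oxy]but-2-enal
Conditions: toluene, 80 °C
Reagents that add atoms: none
Why: Wittig olefination with the stabilised formyl ylide gives the E-enal selectively.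

Step 6
Reactants: 8 (R)-2-oxohex-5-yn-3-yl 2,4-bis[(tert-butyldimethylsilyl)oxy]-6-methylbenzoate; 12 methoxyallene (1-methoxypropa-1,2-diene); 11 (E)-4-[(tert-butyldimethylsilyl)oxy]but-2-enal
Product: 15 (4R,5R,10E)-12-[(tert-butyldimethylsilyl)oxy]-4,9-dihydroxy-4-methyl-3-oxododeca-1,10-dien-7-yn-5-yl 2,4-bis[(tert-butyldimethylsilyl)oxy]-6-methylbenzoate, via allenyl carbinol 13 (not isolated), via allenyl ether diol 14 (not isolated)
Conditions: 12 (2.4 equiv), n-BuLi (2.3 equiv), THF, −78 °C; add 8, −78 °C; then 11 (1.5 equiv), −78 → −40 °C; then 0.5 M HCl, THF, 0 °C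
Reagents that add atoms: water, O
Why: 1-Lithio-1-methoxyallene acts as an acryloyl anion equivalent and adds to the ketone carbonyl, joining two carbonyl carbons (C7–C8) under polar Felkin–Anh control (the weakly coordinating aroyloxy group anti to the incoming nucleophile), which sets C7 as R, i.e. the tertiary OH cis to the C6 ester in the later ring; the second equivalent only deprotonates the terminal alkyne and returns as 12, the resulting acetylide adds 1,2 to enal 11 (the new carbinol is an inconsequential epimer mixture), and dilute acid hydrolyses the allenyl enol ether to the vinyl ketone.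

Step 7
Reactants: 15 (4R,5R,10E)-12-[(tert-butyldimethylsilyl)oxy]-4,9-dihydroxy-4-methyl-3-oxododeca-1,10-dien-7-yn-5-yl 2,4-bis[(tert-butyldimethylsilyl)oxy]-6-methylbenzoate
Product: 17 (6R,7R)-3-[(E)-3-[(tert-butyldimethylsilyl)oxy]prop-1-en-1-yl]-7-hydroxy-7-methyl-8-oxo-5,6,7,8-tetrahydro-1H-isochromen-6-yl 2,4-bis[(tert-butyldimethylsilyl)oxy]-6-methylbenzoate, via ynone 16 (not isolated)
Conditions: MnO2 (20 equiv), CH2Cl2, rt; filter; then DABCO (20 mol %), CHCl3, rt
Reagents that add atoms: none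
Why: MnO2 oxidises the allylic/propargylic alcohol to the ynone, and DABCO then triggers a Rauhut–Currier (Morita–Baylis–Hillman-type) cycloisomerisation: the amine adds to the vinyl ketone, the enolate closes 6-exo-dig onto the ynone, and loss of DABCO leaves an exocyclic methylene oxatriene that closes by oxa-6π electrocyclisation to the 2H-pyran, a bicyclisation known for closely related acyclic ynone/vinyl ketones; no stereocentre is touched.

Step 8
Reactants: 17 (6R,7R)-3-[(E)-3-[(tert-butyldimethylsilyl)oxy]prop-1-en-1-yl]-7-hydroxy-7-methyl-8-oxo-5,6,7,8-tetrahydro-1H-isochromen-6-yl 2,4-bis[(tert-butyldimethylsilyl)oxy]-6-methylbenzoate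
Product: 18 entonaemin A, (6R,7R)-7-hydroxy-3-[(E)-3-hydroxyprop-1-en-1-yl]-7-methyl-8-oxo-5,6,7,8-tetrahydro-1H-isochromen-6-yl 2,4-dihydroxy-6-methylbenzoate
Conditions: TBAF (3.5 equiv), AcOH (3.5 equiv), THF, 0 °C → rt
Reagents that add atoms: none
Why: Fluoride-mediated desilylation removes the two aryl and one primary silyl ether, and buffering with acetic acid avoids base-induced β-elimination of the C6 ester or acyl migration.

**Compound list**

1 | methacrolein (2-methylprop-2-enal) | CC(=C)C=O | starting material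
2 | allenylboronic acid pinacol ester | C=C=CB1OC(C)(C)C(C)(C)O1 | starting material
3 | (S)-2-methylhex-1-en-5-yn-3-ol | C=C(C)[C@@H](O)CC#C | intermediate
4 | orsellinic acid (2,4-dihydroxy-6-methylbenzoic acid) | Cc1cc(O)cc(O)c1C(=O)O | starting material
5 | tert-butyldimethylsilyl 2,4-bis[(tert-butyldimethylsilyl)oxy]-6-methylbenzoate | Cc1cc(O[Si](C)(C)C(C)(C)C)cc(O[Si](C)(C)C(C)(C)C)c1C(=O)O[Si](C)(C)C(C)(C)C | intermediate
6 | 2,4-bis[(tert-butyldimethylsilyl)oxy]-6-methylbenzoic acid | Cc1cc(O[Si](C)(C)C(C)(C)C)cc(O[Si](C)(C)C(C)(C)C)c1C(=O)O | intermediate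
7 | (R)-2-methylhex-1-en-5-yn-3-yl 2,4-bis[(tert-butyldimethylsilyl)oxy]-6-methylbenzoate | Cc1cc(O[Si](C)(C)C(C)(C)C)cc(O[Si](C)(C)C(C)(C)C)c1C(=O)O[C@H](CC#C)C(C)=C | intermediate
8 | (R)-2-oxohex-5-yn-3-yl 2,4-bis[(tert-butyldimethylsilyl)oxy]-6-methylbenzoate | Cc1cc(O[Si](C)(C)C(C)(C)C)cc(O[Si](C)(C)C(C)(C)C)c1C(=O)O[C@H](CC#C)C(C)=O | intermediate
9 | (tert-butyldimethylsilyloxy)acetaldehyde | CC(C)(C)[Si](C)(C)OCC=O | starting material
10 | (triphenylphosphoranylidene)acetaldehyde | O=CC=P(c1ccccc1)(c1ccccc1)c1ccccc1 | starting material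
11 | (E)-4-[(tert-butyldimethylsilyl)oxy]but-2-enal | CC(C)(C)[Si](C)(C)OC/C=C/C=O | intermediate
12 | methoxyallene (1-methoxypropa-1,2-diene) | COC=C=C | starting material
13 | (4R,5R)-4-hydroxy-3-methoxy-4-methylocta-1,2-dien-7-yn-5-yl 2,4-bis[(tert-butyldimethylsilyl)oxy]-6-methylbenzoate (present as its lithium alkoxide/acetylide) | Cc1cc(O[Si](C)(C)C(C)(C)C)cc(O[Si](C)(C)C(C)(C)C)c1C(=O)O[C@H](CC#C)[C@@](C)(O)C(OC)=C=C | intermediate
14 | (4R,5R,10E)-12-[(tert-butyldimethylsilyl)oxy]-4,9-dihydroxy-3-methoxy-4-methyldodeca-1,2,10-trien-7-yn-5-yl 2,4-bis[(tert-butyldimethylsilyl)oxy]-6-methylbenzoate (C9 epimers) | Cc1cc(O[Si](C)(C)C(C)(C)C)cc(O[Si](C)(C)C(C)(C)C)c1C(=O)O[C@H](CC#CC(O)/C=C/CO[Si](C)(C)C(C)(C)C)[C@@](C)(O)C(OC)=C=C | intermediate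
15 | (4R,5R,10E)-12-[(tert-butyldimethylsilyl)oxy]-4,9-dihydroxy-4-methyl-3-oxododeca-1,10-dien-7-yn-5-yl 2,4-bis[(tert-butyldimethylsilyl)oxy]-6-methylbenzoate (C9 epimers) | Cc1cc(O[Si](C)(C)C(C)(C)C)cc(O[Si](C)(C)C(C)(C)C)c1C(=O)O[C@H](CC#CC(O)/C=C/CO[Si](C)(C)C(C)(C)C)[C@@](C)(O)C(=O)C=C | intermediate
16 | (4R,5R,10E)-12-[(tert-butyldimethylsilyl)oxy]-4-hydroxy-4-methyl-3,9-dioxododeca-1,10-dien-7-yn-5-yl 2,4-bis[(tert-butyldimethylsilyl)oxy]-6-methylbenzoate | Cc1cc(O[Si](C)(C)C(C)(C)C)cc(O[Si](C)(C)C(C)(C)C)c1C(=O)O[C@H](CC#CC(=O)/C=C/CO[Si](C)(C)C(C)(C)C)[C@@](C)(O)C(=O)C=C | intermediate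
17 | (6R,7R)-3-[(E)-3-[(tert-butyldimethylsilyl)oxy]prop-1-en-1-yl]-7-hydroxy-7-methyl-8-oxo-5,6,7,8-tetrahydro-1H-isochromen-6-yl 2,4-bis[(tert-butyldimethylsilyl)oxy]-6-methylbenzoate | Cc1cc(O[Si](C)(C)C(C)(C)C)cc(O[Si](C)(C)C(C)(C)C)c1C(=O)O[C@@H]1CC2=C(COC(/C=C/CO[Si](C)(C)C(C)(C)C)=C2)C(=O)[C@]1(C)O | intermediate
18 | entonaemin A | Cc1cc(O)cc(O)c1C(=O)O[C@@H]1CC2=C(COC(/C=C/CO)=C2)C(=O)[C@]1(C)O | target

**Step count and risks**

Total step count: 8. Longest linear sequence: 6 (steps 1, 3, 4, 6, 7, 8).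

Steps most likely to fail:

Step 6. The basic allenyllithium may enolise the α-aroyloxy ketone, Felkin–Anh control may be only moderate, the neighbouring ester may migrate to the new tertiary alkoxide, or the in-flask acetylide trapping may be poor. Fallback: separate the two events and make the ynone by a neutral Pd/Cu acylation instead of acetylide chemistry. It sets out from 8: the cerium reagent made from lithiated 12 and CeCl3 (THF, −78 °C; weakly basic, so the alkyne C–H and the α-hydrogen are left alone) gives 13, and hydrolysis with 0.5 M HCl gives (4R,5R)-4-hydroxy-4-methyl-3-oxooct-1-en-7-yn-5-yl 2,4-bis[(tert-butyldimethylsilyl)oxy]-6-methylbenzoate F1. In parallel, 11 is oxidised (NaClO2, NaH2PO4, 2-methylbut-2-ene) to (E)-4-[(tert-butyldimethylsilyl)oxy]but-2-enoic acid F2, which Ghosez's reagent converts into (E)-4-[(tert-butyldimethylsilyl)oxy]but-2-enoyl chloride F3. Acyl Sonogashira coupling of F1 with F3 (PdCl2(PPh3)2, CuI, Et3N, THF, 0 °C) gives the ynone, and the route is rejoined at 16, which is taken on with DABCO as in step 7.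

Step 7. Under amine catalysis the C6 aroyloxy group is β to the acidic propargylic/γ position and may be lost by E1cB elimination, the tertiary hydroxyl may add to the ynone, or the Rauhut–Currier step may stall. Fallback: close the carbocycle under Lewis-acidic, non-basic conditions by a halo-Michael reaction. It sets out from 16 (isolated after the MnO2 oxidation of 15). MgI2·OEt2 (CH2Cl2, −20 °C) adds iodide to the vinyl ketone, and the magnesium enolate adds to the ynone to give (1R,2R)-2-hydroxy-4-(iodomethyl)-2-methyl-3-oxo-5-[(3E)-5-[(tert-butyldimethylsilyl)oxy]-2-oxopent-3-en-1-ylidene]cyclohexyl 2,4-bis[(tert-butyldimethylsilyl)oxy]-6-methylbenzoate F4. Brief treatment with Et3N (0 °C) eliminates HI to the exocyclic methylene oxatriene, which electrocyclises, and the route is rejoined at 17.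

Step 3. Mitsunobu displacement at an allylic carbinol with a di-ortho-substituted benzoic acid may give SN2′ product or stall. Fallback: move the displacement to the α-keto position. It sets out from 3. Ozonolysis (O3, CH2Cl2/MeOH, −78 °C; Me2S) gives (S)-3-hydroxyhex-5-yn-2-one F5, and nosylation (NsCl, Et3N, cat. DMAP, CH2Cl2, −20 °C) gives (S)-2-oxohex-5-yn-3-yl 4-nitrobenzenesulfonate F6. SN2 displacement by the caesium salt of 6 (Cs2CO3, DMF, 0 °C) inverts the activated α-carbon with no allylic system left, and the route is rejoined at 8.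

**Further compounds**

F1 | step 6 | (4R,5R)-4-hydroxy-4-methyl-3-oxooct-1-en-7-yn-5-yl 2,4-bis[(tert-butyldimethylsilyl)oxy]-6-methylbenzoate | Cc1cc(O[Si](C)(C)C(C)(C)C)cc(O[Si](C)(C)C(C)(C)C)c1C(=O)O[C@H](CC#C)[C@@](C)(O)C(=O)C=C
F2 | step 6 | (E)-4-[(tert-butyldimethylsilyl)oxy]but-2-enoic acid | CC(C)(C)[Si](C)(C)OC/C=C/C(=O)O
F3 | step 6 | (E)-4-[(tert-butyldimethylsilyl)oxy]but-2-enoyl chloride | CC(C)(C)[Si](C)(C)OC/C=C/C(Cl)=O
F4 | step 7 | (1R,2R)-2-hydroxy-4-(iodomethyl)-2-methyl-3-oxo-5-[(3E)-5-[(tert-butyldimethylsilyl)oxy]-2-oxopent-3-en-1-ylidene]cyclohexyl 2,4-bis[(tert-butyldimethylsilyl)oxy]-6-methylbenzoate | Cc1cc(O[Si](C)(C)C(C)(C)C)cc(O[Si](C)(C)C(C)(C)C)c1C(=O)O[C@@H]1CC(=CC(=O)/C=C/CO[Si](C)(C)C(C)(C)C)C(CI)C(=O)[C@]1(C)O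
F5 | step 3 | (S)-3-hydroxyhex-5-yn-2-one | CC(=O)[C@@H](O)CC#C
F6 | step 3 | (S)-2-oxohex-5-yn-3-yl 4-nitrobenzenesulfonate | CC(=O)[C@@H](OS(=O)(=O)c1ccc(cc1)[N+](=O)[O-])CC#C
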